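## The problem

2'-Methoxylupalbigenin (25) is an isoflavone: a benzo-fused 4-pyranone (rings A and C) that carries ring B on C3. It has no stereocentre, so the difficulty is regiochemical. One prenyl group must sit on C6 of ring A, between the hydroxyls on C5 and C7 and not on the similar C8. The second must sit on C3' of ring B, between O2' and O4'. Of the four phenolic oxygens only O2' is methylated. The two trisubstituted alkenes are the fragile part: acid closes them onto the neighbouring phenols as chromans, and they do not survive hydrogenolysis, halogen electrophiles or strong Lewis acids, which narrows the choice of protecting groups. C2 of the pyranone is opened by hydroxide or amines, and the free phloroglucinol-type ring A is easily oxidised. The feature that makes the key step possible is that C5–C6–C7 of ring A is a malonyl unit and C4a is the nucleophilic α-carbon of the vinylogous ester O1–C8a=C4a–C4=O. Cutting C4a–C5 therefore leaves a β-keto ester chain hanging through C8 from C8a of a monocyclic 4-pyranone, with the ester carbon C5 six atoms from C4a. Because O1 is already tied into ring C, C8 is by construction the carbon on the pyranone and C6 the central malonate carbon, so the 6-versus-8 question does not arise.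

## Retrosynthesis

**O4'–Si.** The target 25 is taken back to its 4'-O-triisopropylsilyl ether 24. Ring A needs no protection because its two hydroxyls are created in the ring-forming step. Only O4' must be masked, since a free phenol would capture the ketene of that step. A silyl ether is chosen over benzyl or methoxymethyl because its removal by buffered fluoride needs neither hydrogen nor acid, the two reagents the prenyl groups cannot tolerate.

**C4a–C5 (ring A).** Cutting this bond in 24 gives the tert-butyl β-keto ester 21, a 4-pyranone with the chain C8–C7(=O)–C6(prenyl)–C5(=O)OtBu on the carbon that becomes C8a. The neighbouring cuts at O1–C8a or O1–C2 (the deoxybenzoin logic) would leave an intact phloroglucinol ring whose C-prenylation gives 6/8 and C/O mixtures. Here the prenyl group rides on the one doubly activated carbon of an open chain. The precursor has one ring fewer and no aromatic ring A. The forward reaction must generate an electrophile at C5 strong enough for the modest nucleophile C4a under conditions that spare the alkenes and C2. Thermal loss of tert-butanol to an acylketene does this without acid or base.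

**C6–C7.** The β-keto ester 21 is cut between the ketone carbon and the prenylated carbon, giving the pyranone acetic acid 15 and the prenylmalonic half ester 19. The alternative cut at C7–C8 would acylate the lithiated methyl group of the pyranone with an activated prenylmalonate. That acyl donor carries a very acidic hydrogen and would quench the carbanion. In the chosen polarity the nucleophile is a soft magnesium malonate that tolerates acidic partners, and the carboxyl group it loses drives the reaction (decarboxylative Claisen condensation).

**C7–C8 and C6–CH2.** Acid 15 comes from the methylpyranone 13 by carboxylation of its laterally lithiated methyl group (dienolate 14) with carbon dioxide, an electrophile with no acidity problem. Half ester 19 comes from mono-tert-butyl malonate 16 and prenyl bromide 17 by alkylation of the dianion. Both cuts lead to one-step reactions of simple materials.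

**C3–C1'.** The biaryl-type bond of 13 is cut to the ring B boronate 10 and the triflate 12 of allomaltol 11, which supplies ring C, O1 and the future C8 in one piece. A Suzuki coupling is asked only to tolerate the aryl silyl ether and the pyranone. The enol triflate next to the carbonyl is an activated electrophile.

**C1'–B and O2'–CH3.** Boronate 10 comes from bromide 8 by lithium–bromine exchange and borylation, and 8 from phenol 7 by O-methylation. The bromine is carried from the start because brominating a prenylated phenol would attack the alkene.

**C3'–CH2 and the oxygen pattern of ring B.** Phenol 7 is traced to the 1,1-dimethylallyl ether 5 by an aromatic Claisen rearrangement. In 5 the ether oxygen (the future O2') has the bromine on one ortho carbon, so the allyl group can only move to the carbon between the two oxygens. The rearrangement also frees exactly the hydroxyl that is to be methylated. Ether 5 comes from the propargyl ether 4 by semi-hydrogenation, 4 from phenol 2 and 3-chloro-3-methylbut-1-yne 3, and 2 from 4-bromoresorcinol 1 by silylation of the less hindered hydroxyl. The same silyl group then serves to the end of the synthesis.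

## Roads not taken

**Alternative 1:** Twin Claisen shifts on a complete isoflavone. The cuts are the two aryl–CH2 bonds at C6 and C3'. Heating the bis(1,1-dimethylallyl) ether A1 should cause two [3,3] shifts with allyl inversion and give A2 with both prenyl groups and free hydroxyls at C5 and C2'.
- Merits: both C–C bonds form in one operation and each shift has only one open ortho carbon (C4a and C1' are substituted). Every reaction type is known. The 2'-hydroxyl is released next to a chelated, unreactive 5-hydroxyl, so its selective methylation is straightforward.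
- Weak points: A1 requires a tertiary ether on the chelated, peri-hindered 5-hydroxyl, the hardest oxygen of an isoflavone to alkylate. The ortho dienones can pass the allyl group on by a Cope shift to the open para carbons C8 and C5'. The isoflavone core with four differentiated oxygens must first be built. The two methoxymethyl groups of A2 must be removed by acid beside two ortho-prenyl phenols.
- Comparison: this road is better on precedent, since the chosen plan rests on an untested ring closure. Against that, the chosen plan fixes the C6 pattern by connectivity and not by a preference between ortho and para migration, and it ends with fluoride, not acid. It borrows the same Claisen tactic for ring B in step 4 and shares the para-migration risk there, but at an early stage on a simple arene.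

**Alternative 2:** Annulation of a salicylaldehyde with a silyl alkyne. The cuts are C4–C3 and O1–C2. Salicylaldehyde A3 and alkyne A4 would react with [Cp*RhCl2]2 and Cu(OAc)2: trivalent rhodium cleaves the aldehyde C–H bond, the alkyne inserts, and C–O bond formation closes ring C to give A5.
- Merits: it is the most convergent of the four plans, joining two finished arenes and forming ring C catalytically by a known reaction class. The silyl group can steer the insertion and is removable.
- Weak points: A3 is a phloroglucinaldehyde with the prenyl group between two protected oxygens and one particular hydroxyl free, so making it restates the 6-versus-8 and oxygen-differentiation problem. The aryl group of an alkyne normally ends next to oxygen (flavone sense), so the isoflavone outcome depends entirely on the silyl group overriding this. The aldehyde is flanked on both sides, and two trisubstituted alkenes must survive Cu(OAc)2 at high temperature. After the key step come protodesilylation and acid removal of three methoxymethyl groups.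
- Comparison: this road is shorter in its longest line and uses a precedented ring closure. The chosen plan is more linear, but its ring closure has no regiochemical choice to make, ring A needs no prenylation, and its endgame is one fluoride step.

**Alternative 3:** Ring B from a cyclobutenone and an ynol ether. The cuts are C1'–C2', C3'–C4' and C4'–C5'. Heating cyclobutenone A6 with ynol ether A7 should give a vinylketene, its [2+2] adduct, four-electron opening and six-electron closure to A8.
- Merits: the mechanism fixes the ring B pattern. The methoxyl arrives with the ynol ether at C2', the prenyl group at C3', and the C4' hydroxyl is born free with no protecting group. This is more elegant than the six routine steps the chosen plan spends on ring B.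
- Weak points: A6, a 2-heteroaryl cyclobutenone on a fully decorated chromone, has no short access and is likely to be thermally and base sensitive. The electron-poor C2=C3 bond of the chromone is conjugated with the ketene and offers competing cyclisations. A7 is a sensitive reagent. The prenylation of ring A and the acid removal of two methoxymethyl groups remain unsolved.
- Comparison: this road solves ring B better than the chosen plan and leaves ring A, the harder regiochemical problem, to classical means. The chosen plan does the reverse.

Key step: step 12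

Remark on the chemistry: allomaltol 11 is treated as a purchasable compound (it is otherwise two steps from kojic acid). β-Keto ester 21 is written as its chelated Z-enol, which equilibrates with the keto form (racemic at C6), so no configuration has to be controlled there.

## Route

Step 1
Reactants: 1 4-bromoresorcinol (4-bromobenzene-1,3-diol)
Product: 2 2-bromo-5-[(triisopropylsilyl)oxy]phenol
Conditions: TIPSCl (1.05 equiv), imidazole, CH2Cl2, 0 °C to rt
Reagents that add atoms: triisopropylsilyl chloride, CC(C)[Si](Cl)(C(C)C)C(C)C
Why: Silylation of a phenol; the bulky chloride should take the hydroxyl para to bromine because the other one is flanked by the bromine atom, and any regioisomer or bis-ether is separable at this first stage.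

Step 2
Reactants: 2 2-bromo-5-[(triisopropylsilyl)oxy]phenol; 3 3-chloro-3-methylbut-1-yne
Product: 4 {4-bromo-3-[(2-methylbut-3-yn-2-yl)oxy]phenoxy}tri(propan-2-yl)silane
Conditions: CuCl2·2H2O (cat.), DBU, MeCN, 0 °C
Reagents that add atoms: none
Why: Copper-catalysed propargylic etherification of a phenol with a tertiary propargylic chloride, the standard entry to aryl 1,1-dimethylpropargyl ethers; the mild amine base leaves the aryl silyl ether intact.

Step 3
Reactants: 4 {4-bromo-3-[(2-methylbut-3-yn-2-yl)oxy]phenoxy}tri(propan-2-yl)silane
Product: 5 {4-bromo-3-[(2-methylbut-3-en-2-yl)oxy]phenoxy}tri(propan-2-yl)silane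
Conditions: H2 (1 atm), Pd/CaCO3 poisoned with Pb(OAc)2, quinoline, EtOAc, rt
Reagents that add atoms: none
Why: Lindlar semi-hydrogenation of the terminal alkyne to the vinyl group; the poisoned catalyst should not touch the aryl bromide, and reduction before heating prevents the propargyl ether from closing to a chromene.

Step 4
Reactants: 5 {4-bromo-3-[(2-methylbut-3-en-2-yl)oxy]phenoxy}tri(propan-2-yl)silane
Product: 7 6-bromo-2-(3-methylbut-2-en-1-yl)-3-[(triisopropylsilyl)oxy]phenol, via cyclohexadienone 6 (not isolated)
Conditions: xylenes, 130 °C
Reagents that add atoms: none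
Why: Aromatic Claisen rearrangement; the [3,3] shift inverts the 1,1-dimethylallyl group to a prenyl group and can only end on the carbon between the two oxygens because the other ortho carbon carries bromine, and tautomerisation of 6 frees the hydroxyl that is to become the methyl ether.

Step 5
Reactants: 7 6-bromo-2-(3-methylbut-2-en-1-yl)-3-[(triisopropylsilyl)oxy]phenol
Product: 8 [4-bromo-3-methoxy-2-(3-methylbut-2-en-1-yl)phenoxy]tri(propan-2-yl)silane
Conditions: MeI, K2CO3, acetone, 40 °C
Reagents that add atoms: iodomethane, CI
Why: Williamson methylation of the only free phenol; anhydrous carbonate in acetone should not cleave the triisopropylsilyl aryl ether.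

Step 6
Reactants: 8 [4-bromo-3-methoxy-2-(3-methylbut-2-en-1-yl)phenoxy]tri(propan-2-yl)silane
Product: 10 2-{2-methoxy-3-(3-methylbut-2-en-1-yl)-4-[(triisopropylsilyl)oxy]phenyl}-4,4,5,5-tetramethyl-1,3,2-dioxaborolane, via aryllithium 9 (not isolated)
Conditions: n-BuLi, THF, −78 °C; iPrOBpin, −78 °C to rt; H2O
Reagents that add atoms: 2-isopropoxy-4,4,5,5-tetramethyl-1,3,2-dioxaborolane, CC(C)OB1OC(C)(C)C(C)(C)O1; n-butyllithium, [Li]CCCC (lithium only in intermediate 9)
Why: Lithium–bromine exchange, assisted by the ortho methoxyl, followed by borylation of the aryllithium; the silyl ether is para to lithium and cannot migrate, and the prenyl group is inert at −78 °C.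

Step 7
Reactants: 11 allomaltol (5-hydroxy-2-methyl-4H-pyran-4-one)
Product: 12 6-methyl-4-oxo-4H-pyran-3-yl trifluoromethanesulfonate
Conditions: Tf2O, pyridine, CH2Cl2, −10 to 0 °C
Reagents that add atoms: trifluoromethanesulfonic anhydride, O=S(=O)(OS(=O)(=O)C(F)(F)F)C(F)(F)F
Why: Triflation of the enolic 5-hydroxyl of a 4-pyranone, as practised on kojic acid derivatives, gives a stable enol triflate activated for oxidative addition by the adjacent carbonyl.

Step 8
Reactants: 10 2-{2-methoxy-3-(3-methylbut-2-en-1-yl)-4-[(triisopropylsilyl)oxy]phenyl}-4,4,5,5-tetramethyl-1,3,2-dioxaborolane; 12 6-methyl-4-oxo-4H-pyran-3-yl trifluoromethanesulfonate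
Product: 13 5-{2-methoxy-3-(3-methylbut-2-en-1-yl)-4-[(triisopropylsilyl)oxy]phenyl}-2-methyl-4H-pyran-4-one
Conditions: Pd(PPh3)4 (5 mol %), K3PO4, 1,4-dioxane/H2O (9:1), 80 °C
Reagents that add atoms: none
Why: Suzuki–Miyaura coupling of an aryl boronate with an electron-poor enol triflate under zerovalent palladium forms the C3–C1' bond; phosphate is mild enough for the pyranone and the aryl silyl ether.

Step 9
Reactants: 13 5-{2-methoxy-3-(3-methylbut-2-en-1-yl)-4-[(triisopropylsilyl)oxy]phenyl}-2-methyl-4H-pyran-4-one
Product: 15 2-(5-{2-methoxy-3-(3-methylbut-2-en-1-yl)-4-[(triisopropylsilyl)oxy]phenyl}-4-oxo-4H-pyran-2-yl)acetic acid, via lithium dienolate 14 (not isolated)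
Conditions: LiHMDS (2.2 equiv), THF, −78 °C; CO2, −78 to −20 °C; cold 1 M HCl to pH 3
Reagents that add atoms: carbon dioxide, O=C=O; lithium hexamethyldisilazide, C[Si](C)(C)[N-][Si](C)(C)C.[Li+] (lithium only in intermediate 14)
Why: Lateral deprotonation of a 2-methyl-4-pyranone gives the extended enolate, which reacts with electrophiles at the exocyclic carbon and so restores the pyranone; carboxylation forms the C7–C8 bond, and the acid is taken on without heating.

Step 10
Reactants: 16 mono-tert-butyl malonate (3-tert-butoxy-3-oxopropanoic acid); 17 prenyl bromide (1-bromo-3-methylbut-2-ene)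
Product: 19 2-(tert-butoxycarbonyl)-5-methylhex-4-enoic acid (racemic), via dilithium enolate carboxylate 18 (not isolated)
Conditions: LDA (2.1 equiv), THF, −78 to 0 °C; 17, −78 °C to rt; cold 1 M HCl
Reagents that add atoms: lithium diisopropylamide, CC(C)[N-]C(C)C.[Li+] (lithium only in intermediate 18)
Why: C-alkylation of the dianion of a malonic half ester with an allylic bromide places the prenyl group on the carbon that becomes C6; the stereocentre formed is racemic and is lost again in step 12.

Step 11
Reactants: 15 2-(5-{2-methoxy-3-(3-methylbut-2-en-1-yl)-4-[(triisopropylsilyl)oxy]phenyl}-4-oxo-4H-pyran-2-yl)acetic acid; 19 2-(tert-butoxycarbonyl)-5-methylhex-4-enoic acid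
Product: 21 tert-butyl (2Z)-3-hydroxy-4-(5-{2-methoxy-3-(3-methylbut-2-en-1-yl)-4-[(triisopropylsilyl)oxy]phenyl}-4-oxo-4H-pyran-2-yl)-2-(3-methylbut-2-en-1-yl)but-2-enoate (β-keto ester written as its chelated enol), via acyl imidazolide 20 (not isolated)
Conditions: 15, CDI, THF, rt; then added to 19, MgCl2, Et3N, THF/MeCN, rt to 40 °C; aq. citric acid
Reagents that add atoms: 1,1'-carbonyldiimidazole, O=C(n1ccnc1)n1ccnc1 (imidazole only in intermediate 20)
Why: Masamune–Brooks decarboxylative Claisen condensation; the magnesium enolate of the half ester is C-acylated by the imidazolide and loses carbon dioxide, forming the C6–C7 bond under near-neutral conditions that tolerate the acidic methylene of 20, the silyl ether and both alkenes.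

Step 12
Reactants: 21 tert-butyl (2Z)-3-hydroxy-4-(5-{2-methoxy-3-(3-methylbut-2-en-1-yl)-4-[(triisopropylsilyl)oxy]phenyl}-4-oxo-4H-pyran-2-yl)-2-(3-methylbut-2-en-1-yl)but-2-enoate
Product: 24 5,7-dihydroxy-3-{2-methoxy-3-(3-methylbut-2-en-1-yl)-4-[(triisopropylsilyl)oxy]phenyl}-6-(3-methylbut-2-en-1-yl)-4H-chromen-4-one, via acylketene 22 (not isolated), via dienone tautomer 23 (not isolated)
Conditions: xylenes (0.003 M), 140 °C, slow addition of 21, N2 sweep to remove tBuOH
Reagents that add atoms: none
Why: Proposed new method: on heating, the chelated enol of 21 should lose tert-butanol through a six-membered transition state to give acylketene 22, the known behaviour of tert-butyl β-keto esters that keep one α-hydrogen. Enolisation of the C7 ketone toward C8, favoured by conjugation with the pyranone and reversible through the keto form, turns 22 into a dienylketene (C5=C6–C7=C8–C8a=C4a) whose termini C5 and C4a are six atoms apart. Ring A should then close by a thermal disrotatory six-electron electrocyclisation that forms C4a–C5; because the ketene carbon is attacked in its own plane, this is equally a pseudopericyclic C-acylation of the nucleophilic vinylogous-ester carbon C4a and needs no catalyst. Dienone 23 has only to move the C4a hydrogen to O5 to become the chelated 5,7-dihydroxy arene 24, and this aromatisation makes the sequence irreversible. The closest known reaction types are the thermolysis of tert-butyl β-keto esters and dioxinones to acylketenes that cyclise and aromatise to resorcylates, and the electrocyclisation of dienylketenes to phenols; closure onto a 4-pyranone carbon has not been shown. Site selectivity comes from the tether, since C4a is the only nucleophilic atom that reaches C5 in a six-membered array (C8 lies inside the chain and the oxygen on C4 would need an eight-membered ring), and the 6-prenyl pattern is fixed because O1 and C8 are already in place. Dimerisation of 22 and acylation of the new phenols by 22 are bimolecular and are held back by slow addition at high dilution, while the neutral medium spares both prenyl groups, the silyl ether and C2 of the pyranone. No stereocentre is formed.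

Step 13
Reactants: 24 5,7-dihydroxy-3-{2-methoxy-3-(3-methylbut-2-en-1-yl)-4-[(triisopropylsilyl)oxy]phenyl}-6-(3-methylbut-2-en-1-yl)-4H-chromen-4-one
Product: 25 2'-methoxylupalbigenin (5,7-dihydroxy-3-[4-hydroxy-2-methoxy-3-(3-methylbut-2-en-1-yl)phenyl]-6-(3-methylbut-2-en-1-yl)-4H-chromen-4-one)
Conditions: TBAF, AcOH, THF, 0 °C
Reagents that add atoms: none
Why: Fluoride cleavage of the aryl silyl ether; acetic acid buffers the phenoxides so that C2 of the pyranone is not exposed to base, and the prenyl groups meet no strong acid.

## Compound list

1 | 4-bromoresorcinol | Oc1ccc(Br)c(O)c1 | starting material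
2 | 2-bromo-5-[(triisopropylsilyl)oxy]phenol | Oc1cc(O[Si](C(C)C)(C(C)C)C(C)C)ccc1Br | intermediate
3 | 3-chloro-3-methylbut-1-yne | CC(C)(Cl)C#C | starting material
4 | {4-bromo-3-[(2-methylbut-3-yn-2-yl)oxy]phenoxy}tri(propan-2-yl)silane | C#CC(C)(C)Oc1cc(O[Si](C(C)C)(C(C)C)C(C)C)ccc1Br | intermediate
5 | {4-bromo-3-[(2-methylbut-3-en-2-yl)oxy]phenoxy}tri(propan-2-yl)silane | C=CC(C)(C)Oc1cc(O[Si](C(C)C)(C(C)C)C(C)C)ccc1Br | intermediate
6 | 2-bromo-6-(3-methylbut-2-en-1-yl)-5-[(triisopropylsilyl)oxy]cyclohexa-2,4-dien-1-one (racemic, not isolated) | O=C1C(Br)=CC=C(O[Si](C(C)C)(C(C)C)C(C)C)C1CC=C(C)C | intermediate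
7 | 6-bromo-2-(3-methylbut-2-en-1-yl)-3-[(triisopropylsilyl)oxy]phenol | Oc1c(Br)ccc(O[Si](C(C)C)(C(C)C)C(C)C)c1CC=C(C)C | intermediate
8 | [4-bromo-3-methoxy-2-(3-methylbut-2-en-1-yl)phenoxy]tri(propan-2-yl)silane | COc1c(Br)ccc(O[Si](C(C)C)(C(C)C)C(C)C)c1CC=C(C)C | intermediate
9 | {2-methoxy-3-(3-methylbut-2-en-1-yl)-4-[(triisopropylsilyl)oxy]phenyl}lithium (not isolated) | [Li]c1ccc(O[Si](C(C)C)(C(C)C)C(C)C)c(CC=C(C)C)c1OC | intermediate
10 | 2-{2-methoxy-3-(3-methylbut-2-en-1-yl)-4-[(triisopropylsilyl)oxy]phenyl}-4,4,5,5-tetramethyl-1,3,2-dioxaborolane | COc1c(B2OC(C)(C)C(C)(C)O2)ccc(O[Si](C(C)C)(C(C)C)C(C)C)c1CC=C(C)C | intermediate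
11 | allomaltol (5-hydroxy-2-methyl-4H-pyran-4-one) | Cc1cc(=O)c(O)co1 | starting material
12 | 6-methyl-4-oxo-4H-pyran-3-yl trifluoromethanesulfonate | Cc1cc(=O)c(OS(=O)(=O)C(F)(F)F)co1 | intermediate
13 | 5-{2-methoxy-3-(3-methylbut-2-en-1-yl)-4-[(triisopropylsilyl)oxy]phenyl}-2-methyl-4H-pyran-4-one | Cc1cc(=O)c(-c2ccc(O[Si](C(C)C)(C(C)C)C(C)C)c(CC=C(C)C)c2OC)co1 | intermediate
14 | lithium 3-{2-methoxy-3-(3-methylbut-2-en-1-yl)-4-[(triisopropylsilyl)oxy]phenyl}-6-methylidene-6H-pyran-4-olate (not isolated) | [Li+].[O-]C1=CC(=C)OC=C1-c1ccc(O[Si](C(C)C)(C(C)C)C(C)C)c(CC=C(C)C)c1OC | intermediate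
15 | 2-(5-{2-methoxy-3-(3-methylbut-2-en-1-yl)-4-[(triisopropylsilyl)oxy]phenyl}-4-oxo-4H-pyran-2-yl)acetic acid | OC(=O)Cc1cc(=O)c(-c2ccc(O[Si](C(C)C)(C(C)C)C(C)C)c(CC=C(C)C)c2OC)co1 | intermediate
16 | mono-tert-butyl malonate | CC(C)(C)OC(=O)CC(=O)O | starting material
17 | prenyl bromide (1-bromo-3-methylbut-2-ene) | CC(C)=CCBr | starting material
18 | dilithium salt (enolate carboxylate) of mono-tert-butyl malonate (not isolated) | [Li+].[Li+].[O-]C(=O)C=C([O-])OC(C)(C)C | intermediate
19 | 2-(tert-butoxycarbonyl)-5-methylhex-4-enoic acid (racemic) | CC(C)=CCC(C(=O)O)C(=O)OC(C)(C)C | intermediate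
20 | 2-[2-(1H-imidazol-1-yl)-2-oxoethyl]-5-{2-methoxy-3-(3-methylbut-2-en-1-yl)-4-[(triisopropylsilyl)oxy]phenyl}-4H-pyran-4-one (not isolated) | O=C(Cc1cc(=O)c(-c2ccc(O[Si](C(C)C)(C(C)C)C(C)C)c(CC=C(C)C)c2OC)co1)n1ccnc1 | intermediate
21 | tert-butyl (2Z)-3-hydroxy-4-(5-{2-methoxy-3-(3-methylbut-2-en-1-yl)-4-[(triisopropylsilyl)oxy]phenyl}-4-oxo-4H-pyran-2-yl)-2-(3-methylbut-2-en-1-yl)but-2-enoate (chelated enol of the β-keto ester) | CC(C)(C)OC(=O)/C(CC=C(C)C)=C(\O)Cc1cc(=O)c(-c2ccc(O[Si](C(C)C)(C(C)C)C(C)C)c(CC=C(C)C)c2OC)co1 | intermediate
22 | acylketene: 5-{2-methoxy-3-(3-methylbut-2-en-1-yl)-4-[(triisopropylsilyl)oxy]phenyl}-2-[2-oxo-3-(oxomethylidene)-6-methylhept-5-en-1-yl]-4H-pyran-4-one (not isolated) | O=C=C(CC=C(C)C)C(=O)Cc1cc(=O)c(-c2ccc(O[Si](C(C)C)(C(C)C)C(C)C)c(CC=C(C)C)c2OC)co1 | intermediate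
23 | 7-hydroxy-3-{2-methoxy-3-(3-methylbut-2-en-1-yl)-4-[(triisopropylsilyl)oxy]phenyl}-6-(3-methylbut-2-en-1-yl)-4aH-chromene-4,5-dione (racemic, not isolated) | O=C1C(CC=C(C)C)=C(O)C=C2OC=C(-c3ccc(O[Si](C(C)C)(C(C)C)C(C)C)c(CC=C(C)C)c3OC)C(=O)C12 | intermediate
24 | 4'-O-(triisopropylsilyl)-2'-methoxylupalbigenin | COc1c(-c2coc3cc(O)c(CC=C(C)C)c(O)c3c2=O)ccc(O[Si](C(C)C)(C(C)C)C(C)C)c1CC=C(C)C | intermediate
25 | 2'-methoxylupalbigenin | COc1c(-c2coc3cc(O)c(CC=C(C)C)c(O)c3c2=O)ccc(O)c1CC=C(C)C | target

## Step count and risks

Total: 13 steps. Longest linear sequence: 11 steps (steps 1–6, 8, 9, 11, 12, 13).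

**Step 12 (key step, proposed new method).**
- What may go wrong: bimolecular dimerisation of the acylketene, or acylation of the newly formed phenols by it, may outrun ring closure if C4a is too weak a nucleophile. Loss of isobutene followed by decarboxylation may compete with loss of tert-butanol.
- Fallback (known chemistry): it sets out from 21 and uses the ester as an ordinary Claisen acceptor under base. Heating 21 with methanol in toluene (110 °C, sealed) exchanges the ester by alcohol capture of the same acylketene, the known transacetoacetylation, and gives methyl (2Z)-3-hydroxy-4-(5-{2-methoxy-3-(3-methylbut-2-en-1-yl)-4-[(triisopropylsilyl)oxy]phenyl}-4-oxo-4H-pyran-2-yl)-2-(3-methylbut-2-en-1-yl)but-2-enoate F1. Treatment of F1 with Mg(OMe)2 in methanol at reflux should deprotonate C8 to the extended pyranone enolate, whose C4a attacks the ester carbon in a Claisen condensation of the kind used for pyranone-masked polyketide esters. Aromatisation returns the route at 24, or directly at 25 if the silyl ether is lost in the basic methanol.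

**Step 11.**
- What may go wrong: the imidazolide 20 may enolise at its doubly activated methylene while the hindered, prenyl-substituted magnesium malonate attacks slowly, so that the activated acid is lost to decarboxylation or self-acylation.
- Fallback: it sets out from 15 and moves the prenylation to the end. Coupling of 15 with Meldrum's acid (DCC, DMAP, CH2Cl2, 0 °C) gives 5-[1-hydroxy-2-(5-{2-methoxy-3-(3-methylbut-2-en-1-yl)-4-[(triisopropylsilyl)oxy]phenyl}-4-oxo-4H-pyran-2-yl)ethylidene]-2,2-dimethyl-1,3-dioxane-4,6-dione F2. Heating F2 in tert-butanol/toluene gives tert-butyl 4-(5-{2-methoxy-3-(3-methylbut-2-en-1-yl)-4-[(triisopropylsilyl)oxy]phenyl}-4-oxo-4H-pyran-2-yl)-3-oxobutanoate F3. Alkylation of F3 at the doubly activated C6 with 17 (K2CO3, acetone) returns the route at 21.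

**Step 9.**
- What may go wrong: decarboxylation of the vinylogous β-keto acid during acidification and concentration, and to a lesser degree metalation at the ring carbon next to O1 in place of the methyl group.
- Fallback: it sets out from 13 and 19 and avoids the free acid by reversing the polarity of the chain assembly. Half ester 19 is converted with 1-chloro-N,N,2-trimethylprop-1-en-1-amine into tert-butyl 2-(chlorocarbonyl)-5-methylhex-4-enoate F4. F4 is added at −78 °C to dienolate 14 generated from 13 with excess LiHMDS. F4 is expected to react through the tert-butoxycarbonyl(prenyl)ketene, which the dienolate captures at C8, and the route comes back at 21, bypassing 15 and 20. The cost is the extra equivalent of base consumed by the acidic hydrogen of F4.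

**Step 4 (with its feeders, steps 2 and 3).**
- What may go wrong: onward Cope migration of the allyl group from dienone 6 to the open para carbon (giving the 1,1-dimethylallyl isomer), ionisation of the tertiary ether with loss of isoprene, or poor formation of the hindered tertiary ether in step 2.
- Fallback: it sets out from 2 and returns at 7 in one operation. The sodium phenoxide of 2 (NaH, toluene) is C-alkylated with 17; the non-polar solvent directs the allylic bromide to the ortho carbon, and the only free ortho carbon is the one between the oxygens. No new compound is made on this path (F0).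

## Further compounds

F1 | step 12 | methyl (2Z)-3-hydroxy-4-(5-{2-methoxy-3-(3-methylbut-2-en-1-yl)-4-[(triisopropylsilyl)oxy]phenyl}-4-oxo-4H-pyran-2-yl)-2-(3-methylbut-2-en-1-yl)but-2-enoate | COC(=O)/C(CC=C(C)C)=C(\O)Cc1cc(=O)c(-c2ccc(O[Si](C(C)C)(C(C)C)C(C)C)c(CC=C(C)C)c2OC)co1
F2 | step 11 | 5-[1-hydroxy-2-(5-{2-methoxy-3-(3-methylbut-2-en-1-yl)-4-[(triisopropylsilyl)oxy]phenyl}-4-oxo-4H-pyran-2-yl)ethylidene]-2,2-dimethyl-1,3-dioxane-4,6-dione | CC1(C)OC(=O)C(=C(O)Cc2cc(=O)c(-c3ccc(O[Si](C(C)C)(C(C)C)C(C)C)c(CC=C(C)C)c3OC)co2)C(=O)O1
F3 | step 11 | tert-butyl 4-(5-{2-methoxy-3-(3-methylbut-2-en-1-yl)-4-[(triisopropylsilyl)oxy]phenyl}-4-oxo-4H-pyran-2-yl)-3-oxobutanoate | CC(C)(C)OC(=O)CC(=O)Cc1cc(=O)c(-c2ccc(O[Si](C(C)C)(C(C)C)C(C)C)c(CC=C(C)C)c2OC)co1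
F4 | step 9 | tert-butyl 2-(chlorocarbonyl)-5-methylhex-4-enoate (racemic) | CC(C)=CCC(C(Cl)=O)C(=O)OC(C)(C)C
F0 | step 4 | none | none
A1 | alternative 1 | 7,4'-bis(methoxymethoxy)-5,2'-bis[(2-methylbut-3-en-2-yl)oxy]isoflavone | COCOc1ccc(-c2coc3cc(OCOC)cc(OC(C)(C)C=C)c3c2=O)c(OC(C)(C)C=C)c1
A2 | alternative 1 | 5,2'-dihydroxy-7,4'-bis(methoxymethoxy)-6,3'-diprenylisoflavone | COCOc1ccc(-c2coc3cc(OCOC)c(CC=C(C)C)c(O)c3c2=O)c(O)c1CC=C(C)C
A3 | alternative 2 | 6-hydroxy-2,4-bis(methoxymethoxy)-3-(3-methylbut-2-en-1-yl)benzaldehyde | O=Cc1c(O)cc(OCOC)c(CC=C(C)C)c1OCOC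
A4 | alternative 2 | {[2-methoxy-4-(methoxymethoxy)-3-(3-methylbut-2-en-1-yl)phenyl]ethynyl}trimethylsilane | COCOc1ccc(C#C[Si](C)(C)C)c(OC)c1CC=C(C)C
A5 | alternative 2 | 2-(trimethylsilyl)-5,7,4'-tris-O-(methoxymethyl)-2'-methoxylupalbigenin | COCOc1ccc(-c2c([Si](C)(C)C)oc3cc(OCOC)c(CC=C(C)C)c(OCOC)c3c2=O)c(OC)c1CC=C(C)C
A6 | alternative 3 | 2-[5,7-bis(methoxymethoxy)-6-(3-methylbut-2-en-1-yl)-4-oxo-4H-chromen-3-yl]cyclobut-2-en-1-one | O=C1CC=C1c1coc2cc(OCOC)c(CC=C(C)C)c(OCOC)c2c1=O
A7 | alternative 3 | 1-methoxy-5-methylhex-4-en-1-yne | COC#CCC=C(C)C
A8 | alternative 3 | 5,7-bis-O-(methoxymethyl)-2'-methoxylupalbigenin | COc1c(-c2coc3cc(OCOC)c(CC=C(C)C)c(OCOC)c3c2=O)ccc(O)c1CC=C(C)C
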